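If a run climbs in a straight line, I fold it into a single number before reckoning anything else, so that is where I began with this flask, already followed on Monday.

| setting | Monday's | Friday's | flask |
|---|---|---|---|
| starting material | 20 mM | 20 mM | 20 mM |
| reagent in the second phase | 24 mM | 16 mM | 24.0 mM |
| protic impurity | 0.40 mM | 0.40 mM | 0.400 mM |
| remark | the very flask that is asked about, followed so far | run made earlier |  |
| time |  |  | 6.0 min |
| volume of the second phase over the first |  |  | 0.50 |

| run | time / min | target / % | starting material / % |
|---|---|---|---|
| Monday's | 0.250 | 0.5 | 98.2 |
| Monday's | 0.833 | 2.0 | 96.7 |
| Monday's | 1.33 | 2.8 | 96.3 |
| Monday's | 2.00 | 4.5 | 92.4 |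
| Monday's | 3.00 | 7.5 | 88.6 |
| Friday's | 0.200 | 0.1 | 99.4 |
| Friday's | 0.333 | 0.8 | 97.1 |
| Friday's | 0.667 | 0.6 | 97.6 |
| Friday's | 1.33 | 1.6 | 95.5 |
| Friday's | 2.50 | 3.8 | 94.0 |

(readings scatter by 0.5 percentage points)

- in the second phase: reagent in the second phase; everything else is in the first
- charges count per volume of the first phase; a concentration in a rate is the amount of a species over the volume of its own phase; every rate counts per litre of the first phase
- the analysis behind the earlier runs scatters by 0.5 percentage points, standard deviation
- the earlier runs hold the two phases in the same ratio of volumes as the flask asked about

- delta: doubling the transfer coefficient of the reagent in the second phase, all else as stated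
- beta: doubling the amount of reagent in the second phase, all else as stated

- how much target there is at 6.0 min, in percent of the starting material charged
- the change that raises the amount of target at 6.0 min, in percent of the starting material charged most ("none" if none brings more than 2 percentage points) (delta / beta / none)
- amount of target at 6.0 min, in percent of the starting material charged, after beta

I multiplied Monday's pace of target, 7.5% by 3.00 min, by the asked time and got 15.0%: the fraction of the charge that this pace turns into target within the asked time, a Damköhler number. It stood below one, so I extended the line with little depletion and committed to that figure for the flask.

Friday's pace, read at its last point, was 0.608 of Monday's, and its reagent charge 0.667, so I let the number follow the reagent. Beta then gave 30.0% before trimming for depletion, and no run varied the transfer coefficient, so I chose beta. One number was not quite enough, though: Monday's balance at 3.00 min lacked 3.90%, more than the impurity's 2.00% of the charge.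

The forecast, slightly below my figure, said 14.5%, beta and 27%, holding that “Doubling the reagent doubles the rate”.

The flask gave 15.1%; beta gave 22.9%, below the doubled number, and gained 7.9 percentage points against 1.7 points for delta.

    target → over-reaction product (k = 0.0400 min⁻¹)
    starting material + protic impurity → quenched substrate (k = 340 M⁻¹ min⁻¹)
    starting material + reagent in the reaction phase → target (k = 6.00 M⁻¹ min⁻¹)
    reagent in the reaction phase + target → over-reacted product (k = 8.80 M⁻¹ min⁻¹)
    reagent in the reaction phase ⇌ reagent in the second phase, rate k5*([reagent in the reaction phase] - [reagent in the second phase]/K5) per volume of the first phase (partition coefficient = 2.80, kL = 0.380 min⁻¹)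

In this flask, reagent in the reaction phase was made 4.58 times faster than used up at 1.32 min, each step net, but that ratio was 0.725 at 6.00 min. Its level stood at 7.28 mM at 3.00 min and 7.17 mM at 6.00 min.

For the same flask with 0.16 mM of protic impurity, 0.00800 equiv, I kept the number at 15.0%, since it is reckoned from Monday's chord from time zero and its formula holds no term for the impurity. That flask gave 15.2%, the impurity's loss making no difference.

The earlier runs and the new flask were computed for substances that don't exist.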